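# Proposed synthesis of N-{2-[(6R)-6-(3,4-dimethoxyphenyl)-5,6,7,8-tetrahydroquinolin-6-yl]ethyl}-N-methylacetamide (18)

## The problem

The target 18 is a 5,6,7,8-tetrahydroquinoline in which a saturated four-carbon bridge (C5 to C8) spans the adjacent pyridine carbons C4a and C8a, and C6 of that bridge is an all-carbon quaternary centre carrying a 3,4-dimethoxyphenyl group and a 2-(N-methylacetamido)ethyl chain. C6 is the only stereocentre, so nothing in the molecule can relay configuration to it; it has to be set by an external chiral agent or carried over intact from a stereocentre that is easier to make, and once it is quaternary it can no longer epimerise. The tertiary acetamide will not survive organolithium or Grignard reagents, so the nitrogen must travel in a masked form. The pyridine nitrogen binds Lewis acids and transition metals, and the dimethoxyphenyl ring is sensitive to oxidants and electrophilic halogen. Any electrophilic carbon placed at C8 would be attacked by the chain nitrogen with closure of a six-membered ring. The enabling feature is that C6 is benzylic to the dimethoxyphenyl ring, so that a carbamate oxygen on it makes its C–H bond removable as a configurationally defined carbanion. Its neighbour C5 is a CH2 group on pyridine carbon C4a, a benzylic-type group that can be held on boron and migrates readily from boron to carbon. The boron left on C6 after that migration marks the place from which C7 and C8 are grown before C8 is joined to C8a.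

## Retrosynthesis

**N–acyl and N–benzyl bonds.** Target 18 is cut at the amide N–C(O) bond to secondary amine 17, and 17 is traced to the N-benzyl-N-methyl amine 16. An acetamide could not pass the alkyllithium and Grignard stages, whereas a tertiary amine is inert to both. Benzyl is chosen because the N-benzyl-N-methyl unit comes in one operation from amine 2 and leaves by hydrogenolysis. The forward steps must remove benzyl without touching the N-methyl group or the pyridine ring, then acylate.

**C8–C8a bond.** The carbocycle of 16 is opened between C8 and C8a, giving alkene 14, where C7–C8 is a vinyl group on the quaternary carbon and C8a carries chlorine. A cut at C4a–C5 would require bond formation at the pyridine 3-position, which is the least activated toward either nucleophiles or oxidative addition. A cut at C7–C8 would require a second alkene on the pyridine and a later hydrogenation. C8 must be the nucleophilic partner, because a halide or sulfonate there would quaternise the chain nitrogen. Alkylborane 15, from anti-Markovnikov hydroboration of 14, meets this need and couples at the activated 2-chloropyridine carbon. The precursor is a monocyclic pyridine with an acyclic quaternary carbon.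

**C6–C7 bond.** The vinyl group of 14 is exchanged for boron, leading to tertiary boronic ester 11. Bringing C7 and C8 in on the carbanion partner instead would displace the nitrogen chain from the simplest starting ketone. The olefination at boron, through boronate 12 and iodoalkyl boronic ester 13, is stereoretentive at the migrating carbon and uses the boron atom the key step leaves behind. The forward reaction must add a vinyl nucleophile to a congested tertiary boron and tolerate a halogen electrophile beside an amine and an electron-rich arene.

**C5–C6 bond (key disconnection).** Boronic ester 11 is cut between the quaternary carbon and the picolyl CH2, giving carbamate 5 and picolyl boronic ester 8. In the forward sense, lithiated carbamate 9 adds to the boron of 8, and boronate 10 rearranges by a 1,2-shift of the picolyl group. The aryl group has to sit on the carbanion carbon, since it is what makes that C–H acidic. The picolyl group has to sit on boron: a carbamate with a picolyl CH2 on the neighbouring carbon would lose the carbamate by β-elimination on treatment with base. Both fragments are acyclic and each is two or three steps from purchasable material. The quaternary stereocentre is reduced to a secondary carbinol stereocentre. The forward reaction must transfer that configuration without loss.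

**Carbinol stereocentre and nitrogen chain.** Carbamate 5 comes from alcohol 4 by O-carbamoylation, and 4 from β-amino ketone 3 by enantioselective hydrogenation. Aryl ketones with a β-dialkylamino group are a well-behaved substrate class for this reduction, and this is the only step in the route that creates chirality. Ketone 3 is the Mannich base of acetophenone 1 and amine 2, so the full nitrogen chain is present after the first step.

**C–B bond of the picolyl fragment.** Boronic ester 8 is cut at the CH2–B bond to picolyl chloride 6 and diboron 7. A copper-catalysed boryl substitution is preferred to a palladium-catalysed one because it leaves the aryl C–Cl bond, needed later at C8a, untouched.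

## Roads not taken

Alternative 1: asymmetric ring-closing metathesis. The cut is the C7=C8 bond of a dihydroquinoline. The precursor would be the triene 3-[2-(3,4-dimethoxyphenyl)-2-ethenylbut-3-en-1-yl]-2-ethenylpyridine A1, in which the future C6 carries two enantiotopic vinyl groups. A chiral molybdenum alkylidene of the Mo(N-aryl)(CHCMe2Ph)(biphenolate) type would join the pyridine vinyl group of A1 to one of them and give (6R)-6-(3,4-dimethoxyphenyl)-6-ethenyl-5,6-dihydroquinoline A2.

- **Merits.** One catalytic step forms both the ring and the stereocentre. In economy of chirality this is the better idea, since the chosen plan uses a stoichiometric organolithium at −78 °C and closes the ring separately.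
- **Weak points.**
  - The alkene of A1 that must initiate or terminate the metathesis is a 2-vinylpyridine. Its basic nitrogen sits where it can chelate the Lewis-acidic metal.
  - The catalyst must distinguish two vinyl groups at a centre whose other substituents are an aryl group and a CH2.
  - The central carbon of A1 bears an aryl, a picolyl and two vinyl groups, and such a carbon has no short preparation.
  - After ring closure the vinyl group of A2 still has to become the aminoethyl chain by hydroboration–oxidation, activation, amination and acetylation, and the C7=C8 bond has to be hydrogenated. The sequence becomes longer than the nine steps proposed here.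
- **Comparison.** The chosen plan sets against the elegance of A2 a stereocentre that comes from a reliable ketone hydrogenation and is then only transferred, and a nitrogen chain that is complete from step 1.

Alternative 2: enantioselective α-arylation. The cut is the C6–aryl bond. The bicyclic ketone 7,8-dihydroquinolin-5(6H)-one A3 would be alkylated at C6 to N-methyl-N-[2-(5-oxo-5,6,7,8-tetrahydroquinolin-6-yl)ethyl]acetamide A4. The sodium enolate of A4 would be coupled with 4-bromo-1,2-dimethoxybenzene A5 by a chiral bisphosphine complex of zerovalent palladium. The product is N-{2-[(6R)-6-(3,4-dimethoxyphenyl)-5-oxo-5,6,7,8-tetrahydroquinolin-6-yl]ethyl}-N-methylacetamide A6, which then needs removal of the C5 carbonyl.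

- **Merits.** This is clearly the shortest road, about four steps from A3, and the stereocentre is set catalytically. The aryl partner A5 is a simple purchasable bromide. On step count this road beats the chosen plan outright.
- **Weak points.**
  - Enantioselective α-arylations that create quaternary centres are best established for small α-substituents. In A4 the α-substituent is a chain ending in a Lewis-basic amide.
  - Making A4 from A3 needs a 2-amidoethyl electrophile, which is prone to cyclise on itself.
  - The ketone of A6 is flanked by a quaternary carbon and an electron-poor pyridine. Ionic reduction through a C5 cation is disfavoured, and Wolff–Kishner conditions endanger the acetamide.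
- **Comparison.** The chosen plan has no carbonyl to remove, and its stereochemical outcome does not depend on a ligand–substrate match at a crowded enolate such as that of A4.

Alternative 3: asymmetric allylic alkylation. The cut is the bond from C6 to the first chain carbon. The α-aryl ketone 6-(3,4-dimethoxyphenyl)-7,8-dihydroquinolin-5(6H)-one A7 would be made from A3 and A5 by a racemic α-arylation. The enolate of A7 would then be allylated with allyl acetate A8 and a chiral diphosphine complex of zerovalent palladium. The product is (6R)-6-(3,4-dimethoxyphenyl)-6-(prop-2-en-1-yl)-7,8-dihydroquinolin-5(6H)-one A9.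

- **Merits.** Allylation of stabilised α-aryl ketone enolates to quaternary centres is a strong reaction class, and the enolate geometry of A7 is fixed by the ring. The carbonyl of A9 can be removed while the side chain is still an inert allyl group, which is better than in Alternative 2. The count from A3 is about six steps, somewhat shorter than the chosen plan, and the chirality is catalytic.
- **Weak points.**
  - The allyl group delivered by A8 has one carbon too many. In A9 it must be cleaved oxidatively in the presence of the electron-rich arene and the pyridine, then reductively aminated and acetylated.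
  - The hindered C5 carbonyl of A9 still needs a forcing deoxygenation.
- **Comparison.** The chosen plan has the chain at the right length and oxidation state from the first step and needs no oxidative cleavage or deoxygenation. Its enantiopurity is fixed on a simple ketone rather than at the quaternary centre of A9.

Key step: step 5

## Route

Remark: quinoline numbering is used for the target; its only stereocentre is C6, read from the structure as (R).

Step 1
Reactants: 1 1-(3,4-dimethoxyphenyl)ethan-1-one; 2 N-benzylmethylamine
Product: 3 3-[benzyl(methyl)amino]-1-(3,4-dimethoxyphenyl)propan-1-one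
Conditions: (CH2O)n, conc. HCl (1.1 equiv), i-PrOH, reflux; then aq. NaOH, 0 °C
Reagents that add atoms: formaldehyde (used as paraformaldehyde), C=O
Why: Mannich reaction; the iminium ion from formaldehyde and the secondary amine is attacked by the enol of the methyl ketone, which has a single enolisable position, and the free base is liberated cold and used promptly to limit retro-Michael loss of the amine.

Step 2
Reactants: 3 3-[benzyl(methyl)amino]-1-(3,4-dimethoxyphenyl)propan-1-one
Product: 4 (1S)-3-[benzyl(methyl)amino]-1-(3,4-dimethoxyphenyl)propan-1-ol
Conditions: H2 (8 atm), trans-RuCl2[(R)-xylbinap][(R)-daipen] (0.2 mol %), t-BuOK (2 mol %), i-PrOH, 25 °C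
Reagents that add atoms: none
Why: Asymmetric hydrogenation of an aryl ketone by a RuCl2(diphosphine)(diamine) catalyst (concerted hydride/proton transfer), a reaction established for β-dialkylamino aryl ketones; the carbinol stereocentre is set by the catalyst, the (R)-diphosphine/(R)-diamine pair being expected, by analogy with simple aryl alkyl ketones, to give the (S)-alcohol.

Step 3
Reactants: 4 (1S)-3-[benzyl(methyl)amino]-1-(3,4-dimethoxyphenyl)propan-1-ol
Product: 5 (1S)-3-[benzyl(methyl)amino]-1-(3,4-dimethoxyphenyl)propyl N,N-di(propan-2-yl)carbamate
Conditions: NaH, THF, 0 °C; i-Pr2NCOCl, 0 → 50 °C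
Reagents that add atoms: N,N-diisopropylcarbamoyl chloride, CC(C)N(C(C)C)C(Cl)=O
Why: O-Carbamoylation of the sodium alkoxide with a carbamoyl chloride; the C–O bond at the stereocentre is not broken, so the configuration is retained, and the hindered carbamate is the directing and leaving group for step 5.

Step 4
Reactants: 6 2-chloro-3-(chloromethyl)pyridine; 7 bis(pinacolato)diboron
Product: 8 2-chloro-3-[(4,4,5,5-tetramethyl-1,3,2-dioxaborolan-2-yl)methyl]pyridine
Conditions: CuI (10 mol %), PPh3 (13 mol %), LiOMe (2 equiv), DMF, 25 °C
Reagents that add atoms: none
Why: Copper-catalysed boryl substitution of a benzylic chloride (a boryl–copper species formed from 7 and LiOMe displaces the benzylic chloride); at room temperature and without palladium the aryl C–Cl bond is left for step 7.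

Step 5
Reactants: 5 (1S)-3-[benzyl(methyl)amino]-1-(3,4-dimethoxyphenyl)propyl N,N-di(propan-2-yl)carbamate; 8 2-chloro-3-[(4,4,5,5-tetramethyl-1,3,2-dioxaborolan-2-yl)methyl]pyridine
Product: 11 (3R)-N-benzyl-4-(2-chloropyridin-3-yl)-3-(3,4-dimethoxyphenyl)-N-methyl-3-(4,4,5,5-tetramethyl-1,3,2-dioxaborolan-2-yl)butan-1-amine, via lithiated carbamate 9 (not isolated), via lithium boronate complex 10 (not isolated)
Conditions: s-BuLi (1.2 equiv), Et2O, −78 °C; 8 (1.4 equiv), −78 °C; MgBr2 in MeOH (1 M, 2 equiv), −78 °C → rt
Reagents that add atoms: none
Why: This is a lithiation–borylation: the carbamate carbonyl directs sec-butyllithium to the benzylic C–H of 5, which is replaced by lithium with retention to give the chelated carbanion 9, configurationally stable at −78 °C in diethyl ether. Carbanion 9 attacks the boron atom of 8 with retention at carbon and gives the tetracoordinate boronate 10. On warming, the picolyl CH2 shifts from boron to carbon anti-periplanar to the carbamate C–O bond, which leaves as lithium carbamate; this 1,2-metallate rearrangement inverts the carbon and forms the C5–C6 bond, MgBr2 assisting departure of the carbamate and methanol protonating any 9 released by reversal so that it cannot racemise and re-add. The closest known reaction type is the conversion of enantioenriched secondary benzylic N,N-diisopropylcarbamates and primary alkyl, allyl or benzyl pinacol boronic esters into tertiary boronic esters. No ring is closed. The one new stereocentre (C3 of 11, the future C6) is controlled only by the carbinol configuration of 5 through the retention–retention–inversion sequence, which should translate (S)-5 into (R)-11. The step needs chemoselectivity (benzylic deprotonation over ortho-lithiation of the dimethoxyarene and over the N-benzyl CH2, attack at boron over deprotonation of the picolyl CH2 or addition to the chloropyridine, carbon over oxygen migration) and stereofidelity; these rest on the directing effect of the carbamate, on adding 8 only after the base is consumed, on the Lewis acidity of the boronic ester at −78 °C and on the high migratory aptitude of a benzylic-type carbon.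

Step 6
Reactants: 11 (3R)-N-benzyl-4-(2-chloropyridin-3-yl)-3-(3,4-dimethoxyphenyl)-N-methyl-3-(4,4,5,5-tetramethyl-1,3,2-dioxaborolan-2-yl)butan-1-amine
Product: 14 (3R)-N-benzyl-3-[(2-chloropyridin-3-yl)methyl]-3-(3,4-dimethoxyphenyl)-N-methylpent-4-en-1-amine, via vinyl boronate complex 12 (not isolated), via beta-iodoalkyl boronic ester 13 (not isolated)
Conditions: CH2=CHMgBr (4 equiv), THF, −78 °C → rt; I2, MeOH, −78 °C; NaOMe, MeOH, −78 °C → rt
Reagents that add atoms: vinylmagnesium bromide, C=C[Mg]Br
Why: Zweifel olefination; vinyl addition to boron gives 12, iodine activates the vinyl group so that the tertiary carbon migrates from boron to carbon with retention (13), and methoxide triggers anti elimination of boron and iodide; the reaction is known for tertiary benzylic pinacol boronic esters and leaves the quaternary configuration unchanged.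

Step 7
Reactants: 14 (3R)-N-benzyl-3-[(2-chloropyridin-3-yl)methyl]-3-(3,4-dimethoxyphenyl)-N-methylpent-4-en-1-amine
Product: 16 N-benzyl-2-[(6R)-6-(3,4-dimethoxyphenyl)-5,6,7,8-tetrahydroquinolin-6-yl]-N-methylethan-1-amine, via alkyl-9-BBN borane 15 (not isolated)
Conditions: 9-BBN (2.5 equiv), THF, 0 → 60 °C; then Pd(OAc)2 (5 mol %), SPhos (10 mol %), aq. K3PO4, THF/H2O, 65 °C
Reagents that add atoms: none
Why: Anti-Markovnikov hydroboration of the monosubstituted alkene followed by intramolecular B-alkyl Suzuki–Miyaura coupling (oxidative addition of zerovalent palladium into the activated 2-chloropyridine C–Cl bond, base-assisted transmetalation, reductive elimination) forms C8–C8a and closes the six-membered ring; no stereocentre is formed or disturbed.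

Step 8
Reactants: 16 N-benzyl-2-[(6R)-6-(3,4-dimethoxyphenyl)-5,6,7,8-tetrahydroquinolin-6-yl]-N-methylethan-1-amine
Product: 17 2-[(6R)-6-(3,4-dimethoxyphenyl)-5,6,7,8-tetrahydroquinolin-6-yl]-N-methylethan-1-amine
Conditions: H2 (1 atm), Pd(OH)2/C, MeOH/AcOH, rt
Reagents that add atoms: none
Why: Hydrogenolysis of the N-benzyl group; the N-methyl group, the aryl methyl ethers and the pyridine ring should be inert at ambient pressure, and acetic acid keeps the nitrogen atoms from blocking the catalyst.

Step 9
Reactants: 17 2-[(6R)-6-(3,4-dimethoxyphenyl)-5,6,7,8-tetrahydroquinolin-6-yl]-N-methylethan-1-amine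
Product: 18 N-{2-[(6R)-6-(3,4-dimethoxyphenyl)-5,6,7,8-tetrahydroquinolin-6-yl]ethyl}-N-methylacetamide
Conditions: Ac2O, Et3N, CH2Cl2, 0 °C → rt
Reagents that add atoms: acetic anhydride, CC(=O)OC(C)=O
Why: N-Acylation of a secondary amine by an anhydride (nucleophilic acyl substitution); the pyridine nitrogen is only reversibly acylated and the stereocentre is remote.

## Compound list

1 | 1-(3,4-dimethoxyphenyl)ethan-1-one (3,4-dimethoxyacetophenone) | CC(=O)c1ccc(OC)c(OC)c1 | starting material
2 | N-benzylmethylamine | CNCc1ccccc1 | starting material
3 | 3-[benzyl(methyl)amino]-1-(3,4-dimethoxyphenyl)propan-1-one | COc1ccc(C(=O)CCN(C)Cc2ccccc2)cc1OC | intermediate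
4 | (1S)-3-[benzyl(methyl)amino]-1-(3,4-dimethoxyphenyl)propan-1-ol | COc1ccc([C@@H](O)CCN(C)Cc2ccccc2)cc1OC | intermediate
5 | (1S)-3-[benzyl(methyl)amino]-1-(3,4-dimethoxyphenyl)propyl N,N-di(propan-2-yl)carbamate | COc1ccc([C@@H](OC(=O)N(C(C)C)C(C)C)CCN(C)Cc2ccccc2)cc1OC | intermediate
6 | 2-chloro-3-(chloromethyl)pyridine | ClCc1cccnc1Cl | starting material
7 | bis(pinacolato)diboron | CC1(C)OB(OC1(C)C)B1OC(C)(C)C(C)(C)O1 | starting material
8 | 2-chloro-3-[(4,4,5,5-tetramethyl-1,3,2-dioxaborolan-2-yl)methyl]pyridine | Clc1ncccc1CB1OC(C)(C)C(C)(C)O1 | intermediate
9 | (1S)-3-[benzyl(methyl)amino]-1-(3,4-dimethoxyphenyl)-1-lithiopropyl N,N-di(propan-2-yl)carbamate (lithiated carbamate, formed in the flask) | COc1ccc([C@@]([Li])(OC(=O)N(C(C)C)C(C)C)CCN(C)Cc2ccccc2)cc1OC | intermediate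
10 | lithium boronate complex of 8 and 9: tetracoordinate pinacolato boron bearing the (2-chloropyridin-3-yl)methyl group and the (S)-configured carbamate carbon (formed in the flask) | COc1ccc([C@@]([B-]2(Cc3cccnc3Cl)OC(C)(C)C(C)(C)O2)(OC(=O)N(C(C)C)C(C)C)CCN(C)Cc2ccccc2)cc1OC.[Li+] | intermediate
11 | (3R)-N-benzyl-4-(2-chloropyridin-3-yl)-3-(3,4-dimethoxyphenyl)-N-methyl-3-(4,4,5,5-tetramethyl-1,3,2-dioxaborolan-2-yl)butan-1-amine | COc1ccc([C@](Cc2cccnc2Cl)(CCN(C)Cc2ccccc2)B2OC(C)(C)C(C)(C)O2)cc1OC | intermediate
12 | bromomagnesium vinyl boronate complex of 11: tetracoordinate pinacolato boron bearing a vinyl group and the (R)-configured tertiary carbon (formed in the flask) | COc1ccc([C@](Cc2cccnc2Cl)(CCN(C)Cc2ccccc2)[B-]2(C=C)OC(C)(C)C(C)(C)O2)cc1OC.[Mg+2].[Br-] | intermediate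
13 | (3R)-N-benzyl-3-[(2-chloropyridin-3-yl)methyl]-3-(3,4-dimethoxyphenyl)-5-iodo-N-methyl-4-(4,4,5,5-tetramethyl-1,3,2-dioxaborolan-2-yl)pentan-1-amine, both C4 epimers (formed in the flask) | COc1ccc([C@](Cc2cccnc2Cl)(CCN(C)Cc2ccccc2)C(CI)B2OC(C)(C)C(C)(C)O2)cc1OC | intermediate
14 | (3R)-N-benzyl-3-[(2-chloropyridin-3-yl)methyl]-3-(3,4-dimethoxyphenyl)-N-methylpent-4-en-1-amine | COc1ccc([C@](Cc2cccnc2Cl)(CCN(C)Cc2ccccc2)C=C)cc1OC | intermediate
15 | 9-{(3R)-5-[benzyl(methyl)amino]-3-[(2-chloropyridin-3-yl)methyl]-3-(3,4-dimethoxyphenyl)pentyl}-9-borabicyclo[3.3.1]nonane (formed in the flask) | COc1ccc([C@](Cc2cccnc2Cl)(CCN(C)Cc2ccccc2)CCB2C3CCCC2CCC3)cc1OC | intermediate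
16 | N-benzyl-2-[(6R)-6-(3,4-dimethoxyphenyl)-5,6,7,8-tetrahydroquinolin-6-yl]-N-methylethan-1-amine | COc1ccc([C@]2(CCN(C)Cc3ccccc3)CCc3ncccc3C2)cc1OC | intermediate
17 | 2-[(6R)-6-(3,4-dimethoxyphenyl)-5,6,7,8-tetrahydroquinolin-6-yl]-N-methylethan-1-amine | COc1ccc([C@]2(CCNC)CCc3ncccc3C2)cc1OC | intermediate
18 | N-{2-[(6R)-6-(3,4-dimethoxyphenyl)-5,6,7,8-tetrahydroquinolin-6-yl]ethyl}-N-methylacetamide | COc1ccc([C@]2(CCN(C)C(C)=O)CCc3ncccc3C2)cc1OC | target

## Step count and risk assessment

Total: 9 steps. Longest linear sequence: 8 steps (1, 2, 3, 5, 6, 7, 8, 9); step 4 makes the second fragment.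

**Step 5 (key step).** The most likely failure is loss of stereochemical fidelity or low conversion because formation of boronate 10 is reversible: the new carbon–boron bond joins a fully substituted carbon to a pinacol-shielded boron that carries an ortho-substituted picolyl group. Released 9 can racemise or be quenched before the 1,2-shift takes place. Proton transfer from the picolyl CH2 of 8 to 9 is the second risk. The fallback sets out from 6 and returns at 14. The less hindered neopentyl glycol ester 2-chloro-3-[(5,5-dimethyl-1,3,2-dioxaborinan-2-yl)methyl]pyridine F1 is made from 6 with bis(neopentyl glycolato)diboron under the copper conditions of step 4. It is combined with lithiated 5 as in step 5; the smaller diol makes boronate formation effectively irreversible and the shift faster. The resulting (3R)-N-benzyl-4-(2-chloropyridin-3-yl)-3-(3,4-dimethoxyphenyl)-3-(5,5-dimethyl-1,3,2-dioxaborinan-2-yl)-N-methylbutan-1-amine F2 is taken directly through the Zweifel olefination of step 6 to 14.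

**Step 6.** The most likely failure is incomplete formation of boronate 12 at the congested tertiary boron, or diversion of iodine by the tertiary amine and the electron-rich arene, so that 11 is recovered or oxidised. The fallback sets out from 11 and returns at 16. It replaces the olefination by two Matteson homologations with chloromethyllithium, generated from bromochloromethane and n-BuLi at −78 °C in the presence of the boronic ester. This is a small nucleophile and needs no halogen electrophile. The first homologation inserts C7 with retention and gives (3R)-N-benzyl-3-[(2-chloropyridin-3-yl)methyl]-3-(3,4-dimethoxyphenyl)-N-methyl-4-(4,4,5,5-tetramethyl-1,3,2-dioxaborolan-2-yl)butan-1-amine F3. The second inserts C8 and gives (3R)-N-benzyl-3-[(2-chloropyridin-3-yl)methyl]-3-(3,4-dimethoxyphenyl)-N-methyl-5-(4,4,5,5-tetramethyl-1,3,2-dioxaborolan-2-yl)pentan-1-amine F4. F4 is closed to 16 through its trifluoroborate, as described under step 7.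

**Step 7.** The most likely failure is sequestration of 9-BBN by the amine nitrogen, leaving the hindered vinyl group partly unreacted. Alternatively, protodeboronation of the neopentyl-type borane may outrun a coupling slowed by coordination of palladium to the two nitrogen atoms. The fallback sets out from 14 and returns at 16; it separates hydroboration from coupling. Iridium-catalysed hydroboration with pinacolborane ([Ir(cod)Cl]2, dppe, CH2Cl2, rt) gives the isolable primary boronic ester F4 (structure as in the step 6 fallback). KHF2 in aqueous methanol converts it into potassium {(3R)-5-[benzyl(methyl)amino]-3-[(2-chloropyridin-3-yl)methyl]-3-(3,4-dimethoxyphenyl)pentyl}trifluoroborate F5. F5 is cyclised by intramolecular Suzuki–Miyaura coupling of an alkyltrifluoroborate with the aryl chloride (Pd(OAc)2, RuPhos, K2CO3, toluene/H2O, 80 °C) to 16.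

**Step 2.** The most likely failure is base-induced retro-Michael loss of the amine from 3 in the alkoxide-containing medium, or an enantiomeric ratio below what is needed with this electron-rich ketone. Any shortfall is carried unchanged to 18, because all later steps only transfer configuration. The fallback sets out from 3 and returns at 4. Reduction with NaBH4 in methanol at 0 °C gives racemic 3-[benzyl(methyl)amino]-1-(3,4-dimethoxyphenyl)propan-1-ol F6. F6 is resolved by crystallisation of a diastereomeric salt with an enantiopure mandelic acid, a classical method for 3-amino-1-arylpropan-1-ols. The first candidate is the (S)-mandelate of the (S)-alcohol, (1S)-3-[benzyl(methyl)amino]-1-(3,4-dimethoxyphenyl)propan-1-ol (S)-mandelate F7. Treatment of F7 with aqueous base returns 4.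

## Further compounds

F1 | step 5 | 2-chloro-3-[(5,5-dimethyl-1,3,2-dioxaborinan-2-yl)methyl]pyridine | Clc1ncccc1CB1OCC(C)(C)CO1
F2 | step 5 | (3R)-N-benzyl-4-(2-chloropyridin-3-yl)-3-(3,4-dimethoxyphenyl)-3-(5,5-dimethyl-1,3,2-dioxaborinan-2-yl)-N-methylbutan-1-amine | COc1ccc([C@](Cc2cccnc2Cl)(CCN(C)Cc2ccccc2)B2OCC(C)(C)CO2)cc1OC
F3 | step 6 | (3R)-N-benzyl-3-[(2-chloropyridin-3-yl)methyl]-3-(3,4-dimethoxyphenyl)-N-methyl-4-(4,4,5,5-tetramethyl-1,3,2-dioxaborolan-2-yl)butan-1-amine | COc1ccc([C@](Cc2cccnc2Cl)(CCN(C)Cc2ccccc2)CB2OC(C)(C)C(C)(C)O2)cc1OC
F4 | step 6 | (3R)-N-benzyl-3-[(2-chloropyridin-3-yl)methyl]-3-(3,4-dimethoxyphenyl)-N-methyl-5-(4,4,5,5-tetramethyl-1,3,2-dioxaborolan-2-yl)pentan-1-amine | COc1ccc([C@](Cc2cccnc2Cl)(CCN(C)Cc2ccccc2)CCB2OC(C)(C)C(C)(C)O2)cc1OC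
F5 | step 7 | potassium {(3R)-5-[benzyl(methyl)amino]-3-[(2-chloropyridin-3-yl)methyl]-3-(3,4-dimethoxyphenyl)pentyl}trifluoroborate | COc1ccc([C@](Cc2cccnc2Cl)(CCN(C)Cc2ccccc2)CC[B-](F)(F)F)cc1OC.[K+]
F6 | step 2 | racemic 3-[benzyl(methyl)amino]-1-(3,4-dimethoxyphenyl)propan-1-ol | COc1ccc(C(O)CCN(C)Cc2ccccc2)cc1OC
F7 | step 2 | (1S)-3-[benzyl(methyl)amino]-1-(3,4-dimethoxyphenyl)propan-1-ol (S)-mandelate (1:1 salt) | COc1ccc([C@@H](O)CCN(C)Cc2ccccc2)cc1OC.O[C@@H](c1ccccc1)C(=O)O
A1 | alternative 1 | 3-[2-(3,4-dimethoxyphenyl)-2-ethenylbut-3-en-1-yl]-2-ethenylpyridine | C=Cc1ncccc1CC(C=C)(C=C)c1ccc(OC)c(OC)c1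
A2 | alternative 1 | (6R)-6-(3,4-dimethoxyphenyl)-6-ethenyl-5,6-dihydroquinoline | COc1ccc([C@]2(C=C)C=Cc3ncccc3C2)cc1OC
A3 | alternative 2 | 7,8-dihydroquinolin-5(6H)-one | O=C1CCCc2ncccc21
A4 | alternative 2 | N-methyl-N-[2-(5-oxo-5,6,7,8-tetrahydroquinolin-6-yl)ethyl]acetamide (racemic) | CC(=O)N(C)CCC1CCc2ncccc2C1=O
A5 | alternative 2 | 4-bromo-1,2-dimethoxybenzene | COc1ccc(Br)cc1OC
A6 | alternative 2 | N-{2-[(6R)-6-(3,4-dimethoxyphenyl)-5-oxo-5,6,7,8-tetrahydroquinolin-6-yl]ethyl}-N-methylacetamide | COc1ccc([C@]2(CCN(C)C(C)=O)CCc3ncccc3C2=O)cc1OC
A7 | alternative 3 | 6-(3,4-dimethoxyphenyl)-7,8-dihydroquinolin-5(6H)-one (racemic) | COc1ccc(C2CCc3ncccc3C2=O)cc1OC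
A8 | alternative 3 | allyl acetate (prop-2-en-1-yl acetate) | CC(=O)OCC=C
A9 | alternative 3 | (6R)-6-(3,4-dimethoxyphenyl)-6-(prop-2-en-1-yl)-7,8-dihydroquinolin-5(6H)-one | COc1ccc([C@]2(CC=C)CCc3ncccc3C2=O)cc1OC
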